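Locants used throughout: the core is numbered as spiro[4.5]decane (ring A = C1–C5, ring B = C5–C10; C1 carbinol, C2 triene-bearing, C5 spiro, C6 arm-bearing, C7 enal-bearing, C10 methyl carbinol); the arm on C6 is C1′–C3′. The "C10 face" and "C6 face" of ring A are the faces syn to those two substituents of C5.

## The problem

The target 42 is a spiro[4.5]decane in which ring A and ring B share only the quaternary carbon C5. Four of its five stereocentres (C1, C5, C6, C10) crowd around that atom, and two of them (C5, C10) are fully substituted and adjacent. Ring B carries the 3-hydroxypropyl arm on C6, a tetrasubstituted exocyclic enal at C7 (formyl syn to C6) and the tertiary carbinol C10. Ring A carries the C1 alcohol and, trans to it on C2, a cross-conjugated triene that ends in a (Z)-allylic alcohol and a prenyl tail. Only C10 can sensibly be set by a reagent; C5 and C6 must then follow from C10, and C1 and C2 from C5, for which the C10 hydroxyl, lying on the same side of ring B as C1, is the natural handle. The enal (γ-hydrogens, sensitive to ozone, hydride and carbanions) and the triene with its allylic alcohol (sensitive to acid and oxidants) must come late. A free C10 hydroxyl β to a C1 carbonyl would invite retro-aldol cleavage, which fixes the order of protecting-group events. The enabling feature is that C1 and C3′ are both joined through C5–C6 and sit cis on ring B: C1, C5, C6, C1′, C2′ and C3′ are the six atoms of a cyclohexene whose cleavage at C1=C3′ leaves a C1 carbonyl and the arm, and that cyclohexene, fused to ring B along C5–C6, is the retron of an intramolecular Diels–Alder reaction between a 1-vinylcyclopentene and a tethered vinyl ketone.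

## Retrosynthesis

**Triene last.** 42 comes from its tris-silyl ether 41 by one acidic fluoride treatment. In 41 the sp2–sp2 bond between the 1,1-disubstituted alkene carbon on C2 and the (E)-alkene is cut, giving the 2-iodoalkene 32 and the dienylstannane 40. An olefination at the (E)-alkene would give geometric mixtures, and a triene carried earlier would not survive acid, chromium or hydride. 32 contains no polyene and 40 is a nine-carbon piece. The Stille coupling has to retain both geometries under neutral conditions that the enal tolerates.

**Side chain.** 40 is cut at its diene single bond into the (Z)-iodide 38 and the bis-stannane 39. 38 is the silyl ether of 37, which is cut between the alkene and the homoprenyl group into propargyl alcohol 34 and the bromide 33 (as its Grignard reagent 35). An anti-carbomagnesiation places the hydroxymethyl group and the iodine cis, exactly the geometry of the trisubstituted alkene, which an aldehyde-based olefination would not give.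

**Enal.** The C7=C bond of 32 is traced to the tertiary allylic alcohol 31 and then to the ketone 29 plus isopropenylmagnesium bromide 30. Addition followed by 1,3-oxidative transposition is preferred to a phosphonate olefination, which would need base at a hindered ketone with an epimerisable C6. The forward step must deliver the formyl group syn to C6.

**C2 carbon.** 29 goes back through the iodoalkene ketal 28, the alkyne 27 and the diol 26 to the epoxide 23 and ethynyltrimethylsilane 24; the C2–C(sp) bond is cut. Alkenylating an enolate of a C1 ketone would leave both C2 and the later C1 reduction uncontrolled. Anti-opening of an epoxide fixes the trans C1–OH/C2–C relationship, and the neopentyl character of C1 fixes the site of attack. The alkyne is a robust two-carbon placeholder that becomes the 2-iodoalkene.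

**Epoxide.** 23 comes from the alkene 22, whose free C10 hydroxyl must deliver oxygen to the ring A face syn to C10. 22 comes from the silyl ether 21, 21 from the enol triflate 20, and 20 from the ketone 19. The C1 oxygen of 19 is given up and returned on the correct face; this is the price of full stereocontrol in ring A.

**Temporary ring.** 19 is the silyl ether of the hydroxy ketone 18, which arises from the ketal 16 by cleaving C1=C3′. 16 is the C7 ketal of the tricyclic ketone 15. The ketal distinguishes the two ketones that the cleavage would otherwise leave side by side.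

**Key disconnection.** 15 is cut at C5–C6 and C1′–C2′ to the trienone 14, which has a single stereocentre. The forward cycloaddition has to form the quaternary C5 and the adjacent C6 with cis fusion and with the face dictated by C10.

**Dienophile and diene.** 14 comes from the allylic alcohol 13 by oxidation, so the reactive vinyl ketone appears only at the last moment. 13 comes from the bromide 11 and the vinylstannane 12. 11 comes from the aldehyde 9 and vinylmagnesium bromide 10. 9 comes from the terminal alkene 8, the silyl ether of 7. A terminal alkene is chosen as the masked aldehyde because unmasking an acetal would need acid that a tertiary allylic silyl ether would not tolerate.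

**Carbinol.** 7 is cut at the C10–CH3 bond to the ketone 5 and dimethylzinc 6, a catalytic asymmetric addition that sets the only stereocentre not derived from another. 5 comes from 1,2-dibromocyclopentene 3 (through the lithium reagent 4) and the N-methoxy-N-methylamide 2, which is made from the acid chloride 1.

## Roads not taken

Alternative 1: Cut C9–C10 of ring B. SmI2 would reduce the primary C9 iodide of the open-chain iodo keto diester A1, and the organosamarium would add to the C10 acetyl carbonyl while samarium bridges it to the C1 methyl ester, closing ring B as the hydroxy ester A2 and creating the C10 carbinol.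
- Merits: the closure is mild; the chelate gives a clear model for C10 relative to C5; the C7 oxygen and the protected arm are present from the start, so no ozonolysis and no ketal are needed. A later Dieckmann closure of the tert-butyl ester arm would give ring A as a β-keto ester, a better platform for functionalising C2 than the ketone of the chosen plan.
- Weak points: A1 already contains quaternary C5 flanked by C6 and C7 in an open chain, so the hardest centre is moved into the preparation of A1 and not solved. The β-keto ester is itself reducible by SmI2. The step makes one ring, one bond and one stereocentre.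
- Comparison: for ring A and C2 this road is at least as good. The chosen plan sets against it that C5 is made inside a preformed cyclopentene together with C6 and two rings, from a precursor with one stereocentre.

Alternative 2: Cut C6–C7 and C4–C5. Me2AlCl would activate the C7 aldehyde of the 1-alkenylcyclobutanol A3; the C5=C6 alkene attacks through C6, closing ring B, and the cation developing at C5 is quenched by a 1,2-shift of a cyclobutane CH2 (C4), which turns the cyclobutanol into the C1 cyclopentanone of the spiro ketone A4.
- Merits: ring B, the spiro centre, ring A and the C1 carbonyl arise in one operation, with the arm and a C7 oxygen in place. On paper this is the shortest of the four roads, and it needs no temporary ring.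
- Weak points: the C5/C6 relationship depends on the geometry of a trisubstituted alkene flanked by two fully substituted carbons, which is hard to obtain pure. The facial choice relative to C10 is the same oxygen-versus-methyl question as in the chosen plan, but in a cationic chair without a geometric lock on the fusion. Carbonyl-ene reaction, proton loss and ionisation next to the C10 silyl ether compete.
- Comparison: better in step economy. The chosen plan sets against it a concerted closure in which the fusion stereochemistry is fixed by the diene geometry and only one selectivity stays open.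

Alternative 3: Cut C6–C1′ and C4–C5 on a preformed ring B. The Grignard reagent A6, with catalytic CuBr·SMe2, would add to C6 of the enone ester A5 anti to the C7 silyloxy group, and the β-keto ester enolate would be alkylated at C5 by the bromocrotonate A7 anti to the new arm, giving the keto diester A8 in one operation.
- Merits: both half-reactions are robust and scalable; the C5/C6 relationship follows from a dependable trans alkylation; the arm arrives at its final oxidation level. As a key step it is safer than a cycloaddition at a fully substituted diene terminus.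
- Weak points: C10 must afterwards be made by methyl addition to the hindered ketone of a β-keto ester (uncertain face, retro-Claisen risk). Ring A still needs another C–C bond. The C7 centre that steers the step must be made enantiopure and is then erased. Two esters need redox adjustment.
- Comparison: more reliable at the key step, longer and less controlled afterwards. The chosen plan sets against it that C10 is set first by a catalyst and then controls C5 and C6, and that ring A exists before the key step.

Key step: step 9

Assumption (chemistry): the antipode of the bis(sulfonamide) diol ligand in step 3 is taken to be the one that delivers methyl to the ketone face giving (S)-7; both antipodes are accessible and the sense is to be confirmed on 7.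

## Route

Step 1
Reactants: 1 pent-4-enoyl chloride
Product: 2 N-methoxy-N-methylpent-4-enamide
Conditions: MeNHOMe·HCl, Et3N, CH2Cl2, 0 °C → rt
Reagents that add atoms: N,O-dimethylhydroxylamine hydrochloride, CNOC.Cl
Why: Acyl substitution of an acid chloride by the amine; the N-methoxy-N-methylamide is the acyl donor that stops at the ketone in step 2.

Step 2
Reactants: 3 1,2-dibromocyclopent-1-ene; 2 N-methoxy-N-methylpent-4-enamide
Product: 5 1-(2-bromocyclopent-1-en-1-yl)pent-4-en-1-one, via (2-bromocyclopent-1-en-1-yl)lithium 4 (not isolated)
Conditions: 3, n-BuLi, THF, −78 °C; then 2, −78 → 0 °C; H2O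
Reagents that add atoms: none
Why: Single bromine–lithium exchange gives the alkenyllithium, which is stable at −78 °C; its adduct with the amide is a chelated tetrahedral intermediate that releases the ketone only on quench, so no over-addition occurs.

Step 3
Reactants: 5 1-(2-bromocyclopent-1-en-1-yl)pent-4-en-1-one; 6 dimethylzinc
Product: 7 (2S)-2-(2-bromocyclopent-1-en-1-yl)hex-5-en-2-ol
Conditions: Me2Zn, Ti(OiPr)4, trans-cyclohexane-1,2-diamine bis(2-hydroxybornane-10-sulfonamide) ligand (10 mol %), toluene/hexane, rt
Reagents that add atoms: none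
Why: Titanium/bis(sulfonamide) diol-catalysed asymmetric 1,2-addition of a dialkylzinc to a ketone, a reaction that accepts conjugated alkenyl ketones. The catalyst distinguishes the sp2 flank from the sp3 chain and so sets C10 (S).

Step 4
Reactants: 7 (2S)-2-(2-bromocyclopent-1-en-1-yl)hex-5-en-2-ol
Product: 8 (2S)-2-(2-bromocyclopent-1-en-1-yl)hex-5-en-2-yl triethylsilyl ether
Conditions: Et3SiOTf, 2,6-lutidine, CH2Cl2, −78 → 0 °C
Reagents that add atoms: triethylsilyl trifluoromethanesulfonate, CC[Si](CC)(CC)OS(=O)(=O)C(F)(F)F
Why: Silyl triflate/lutidine silylation of a tertiary alcohol; the ether blocks ionisation and later retro-aldol cleavage and supplies the steric element at C10 for step 9.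

Step 5
Reactants: 8 (2S)-2-(2-bromocyclopent-1-en-1-yl)hex-5-en-2-yl triethylsilyl ether
Product: 9 (4S)-4-(2-bromocyclopent-1-en-1-yl)-4-(triethylsilyloxy)pentanal
Conditions: OsO4 (2 mol %), NaIO4, 2,6-lutidine, dioxane/H2O (3:1), rt
Reagents that add atoms: osmium tetroxide, O=[Os](=O)(=O)=O; sodium periodate, [Na+].[O-]I(=O)(=O)=O
Why: Lemieux–Johnson cleavage; osmylation takes only the monosubstituted alkene, because the tetrasubstituted bromoalkene is sterically and electronically inert. The buffered, neutral medium spares the tertiary allylic silyl ether.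

Step 6
Reactants: 9 (4S)-4-(2-bromocyclopent-1-en-1-yl)-4-(triethylsilyloxy)pentanal; 10 vinylmagnesium bromide
Product: 11 (6S)-6-(2-bromocyclopent-1-en-1-yl)-6-(triethylsilyloxy)hept-1-en-3-ol (both C3 epimers)
Conditions: CH2=CHMgBr, THF, −78 °C
Reagents that add atoms: none
Why: Grignard addition to an aldehyde; the alkenyl bromide does not exchange at −78 °C, and the new carbinol centre is removed by oxidation in step 8.

Step 7
Reactants: 11 (6S)-6-(2-bromocyclopent-1-en-1-yl)-6-(triethylsilyloxy)hept-1-en-3-ol; 12 tributyl(vinyl)stannane
Product: 13 (6S)-6-(2-ethenylcyclopent-1-en-1-yl)-6-(triethylsilyloxy)hept-1-en-3-ol (both C3 epimers)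
Conditions: CH2=CHSnBu3, Pd(PPh3)4 (5 mol %), CuI (10 mol %), DMF, 80 °C
Reagents that add atoms: none
Why: Stille coupling of a cyclic alkenyl bromide with a vinylstannane, copper-assisted because the bromide is tetrasubstituted; it completes the 1-vinylcyclopentene diene with the tether on the diene terminus.

Step 8
Reactants: 13 (6S)-6-(2-ethenylcyclopent-1-en-1-yl)-6-(triethylsilyloxy)hept-1-en-3-ol
Product: 14 (6S)-6-(2-ethenylcyclopent-1-en-1-yl)-6-(triethylsilyloxy)hept-1-en-3-one
Conditions: Dess–Martin periodinane, NaHCO3, CH2Cl2, 0 °C
Reagents that add atoms: none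
Why: Buffered periodinane oxidation of a secondary allylic alcohol to the vinyl ketone; the product is filtered cold and used at once so that the dienophile appears only when the diene is in place.

Step 9
Reactants: 14 (6S)-6-(2-ethenylcyclopent-1-en-1-yl)-6-(triethylsilyloxy)hept-1-en-3-one
Product: 15 tricyclic ketone (5S,6S,10S): ring B with C7 ketone and C10 methyl/triethylsilyloxy, cis-fused along C5–C6 to a cyclohexene (C5, C1=C3′, C2′, C1′, C6) that shares C5–C1 with cyclopentane ring A
Conditions: toluene (0.01 M), BHT (cat.), 80 °C
Reagents that add atoms: none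
Why: A thermal, concerted [4+2] cycloaddition (type 1 intramolecular Diels–Alder) joins the diene C5=C1–C3′=C2′ to the vinyl ketone C6=C1′ through the tether C10–C9–C8–C7; the closest known reaction type is the cyclisation of 1,7,9-decatrien-3-ones and of 2-tethered 1-vinylcycloalkenes that form angular quaternary carbons. Ring B closes in the fused mode as the six-membered tether ring through C5–C6 with the ketone inside the ring, and the cyclohexene closes through C1′–C2′, leaving the alkene at C1=C3′. C5 and C6 are fixed relative to each other by geometry: the tether is the Z substituent of the diene terminus, so only one type of transition state is reachable, and it gives the cis fusion with C1 and C1′ on the same side of ring B. Their absolute sense comes from C10: with C9 turned toward the dienophile, one remaining C10 substituent must point into the crowded interior of the s-cis diene and the other toward the ring CH2 (C4). The slimmer oxygen is expected inside and the methyl outside (least A(1,3) strain), which places the C10 oxygen cis to C1 on ring B. The step therefore needs selectivity only between two cis-fused transition states, since regiochemistry and fusion are set by the tether. The diene cannot escape by a [1,5]-hydrogen shift because its Z substituent C10 bears no hydrogen, and dilution with a radical inhibitor suppresses polymerisation of the vinyl ketone.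

Step 10
Reactants: 15 tricyclic ketone
Product: 16 C7 ethylene ketal (1,3-dioxolane) of 15
Conditions: (Me3SiOCH2)2, Me3SiOTf (5 mol %), CH2Cl2, −78 → −20 °C
Reagents that add atoms: 1,2-bis(trimethylsilyloxy)ethane, C[Si](C)(C)OCCO[Si](C)(C)C
Why: Aprotic silyl triflate-catalysed ketalisation at low temperature, chosen so that C6 does not epimerise and the tertiary silyl ether survives; C7 is masked for the ozone, hydride, enolate and organometallic steps that follow.

Step 11
Reactants: 16 C7 ethylene ketal of 15
Product: 18 6-(3-hydroxypropyl)-10-methyl-10-(triethylsilyloxy)spiro[4.5]decane-1,7-dione 7-ethylene ketal (core configuration as in 15), via keto aldehyde 17 (not isolated)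
Conditions: O3, CH2Cl2/MeOH (4:1), −78 °C; PPh3, −78 °C → rt; then NaBH4, −78 °C
Reagents that add atoms: ozone, [O-][O+]=O
Why: Ozonolysis of the only alkene gives the C1 ketone and the C3′ aldehyde. Borohydride at −78 °C reduces the aldehyde and leaves the neopentyl cyclopentanone, so the aldol-prone keto aldehyde is never isolated.

Step 12
Reactants: 18 hydroxy ketone
Product: 19 6-[3-(tert-butyldiphenylsilyloxy)propyl]-10-methyl-10-(triethylsilyloxy)spiro[4.5]decane-1,7-dione 7-ethylene ketal
Conditions: t-BuPh2SiCl, imidazole, DMF, rt
Reagents that add atoms: tert-butyl(chloro)diphenylsilane, CC(C)(C)[Si](Cl)(c1ccccc1)c1ccccc1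
Why: Standard silylation of a primary alcohol; this silyl group survives the later selective removal of the tertiary triethylsilyl ether.

Step 13
Reactants: 19 silyl ether ketone
Product: 20 C1 enol triflate of 19 (C1=C2 alkene, trifluoromethanesulfonyloxy on C1)
Conditions: KN(SiMe3)2, THF, −78 °C; then PhNTf2, −78 → 0 °C
Reagents that add atoms: N-phenylbis(trifluoromethanesulfonimide), O=S(=O)(N(c1ccccc1)S(=O)(=O)C(F)(F)F)C(F)(F)F
Why: The C1 ketone can enolise only toward C2 because C5 is quaternary, and the enolate is trapped on oxygen. The C10 silyl ether prevents retro-aldol cleavage and the ketal keeps C7 silent.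

Step 14
Reactants: 20 enol triflate
Product: 21 6-[3-(tert-butyldiphenylsilyloxy)propyl]-10-methyl-10-(triethylsilyloxy)spiro[4.5]dec-1-en-7-one ethylene ketal
Conditions: Pd(OAc)2 (5 mol %), PPh3, HCO2H, n-Bu3N, DMF, 60 °C
Reagents that add atoms: none
Why: Palladium-catalysed formate reduction of an alkenyl triflate (oxidative addition, formate-to-hydride exchange, reductive elimination) gives the C1=C2 cyclopentene without touching the other groups.

Step 15
Reactants: 21 cyclopentene silyl ether
Product: 22 6-[3-(tert-butyldiphenylsilyloxy)propyl]-10-hydroxy-10-methylspiro[4.5]dec-1-en-7-one ethylene ketal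
Conditions: HF·pyridine, pyridine, THF, 0 °C → rt
Reagents that add atoms: none
Why: Buffered HF cleaves the triethylsilyl ether and leaves the tert-butyldiphenylsilyl ether and the dioxolane. The hydroxyl is freed only now that no carbonyl at C1 can trigger retro-aldol cleavage.

Step 16
Reactants: 22 homoallylic alcohol
Product: 23 1,2-epoxide of 22 with the oxirane oxygen on the ring A face syn to C10
Conditions: VO(acac)2 (10 mol %), t-BuOOH, CH2Cl2, rt
Reagents that add atoms: tert-butyl hydroperoxide, CC(C)(C)OO
Why: Vanadium-catalysed hydroxyl-directed epoxidation of a homoallylic alcohol. The C10 hydroxyl is gauche to C1 and sits above the C1=C2 alkene, so the peroxide oxygen is delivered to the C10 face, which sets the configuration of the C1 oxygen.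

Step 17
Reactants: 23 epoxide; 24 ethynyltrimethylsilane
Product: 26 2-ethynyl-6-[3-(tert-butyldiphenylsilyloxy)propyl]-1,10-dihydroxy-10-methylspiro[4.5]decan-7-one ethylene ketal (C1–OH syn to C10; C2 ethynyl trans to it), via C-silyl alkyne 25 (not isolated)
Conditions: Me3SiC≡CH, n-BuLi, THF, −78 °C; BF3·OEt2, then 23, −78 °C; then K2CO3, MeOH, rt
Reagents that add atoms: none
Why: BF3-assisted SN2 opening of an epoxide by a lithium acetylide; attack occurs at C2 because C1 is neopentyl, and anti to the oxirane oxygen, which sets C2 and gives the trans hydroxy/alkynyl pair. Methanolysis then removes the C-silyl group.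

Step 18
Reactants: 26 alkyne diol
Product: 27 C1 tert-butyldimethylsilyl ether of 26 (C10 hydroxyl free)
Conditions: t-BuMe2SiOTf (1.2 equiv), 2,6-lutidine, CH2Cl2, −78 °C
Reagents that add atoms: tert-butyldimethylsilyl trifluoromethanesulfonate, CC(C)(C)[Si](C)(C)OS(=O)(=O)C(F)(F)F
Why: At −78 °C the silyl triflate silylates the secondary hydroxyl and leaves the hindered tertiary one; C1 must be protected before the chromium oxidation of step 22.

Step 19
Reactants: 27 terminal alkyne
Product: 28 2-(1-iodoethenyl) analogue of 27 (iodine on the alkene carbon attached to C2)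
Conditions: Ni(dppp)Cl2 (5 mol %), i-Bu2AlH (2.5 equiv), THF, 0 °C → rt; then N-iodosuccinimide, −78 → 0 °C
Reagents that add atoms: N-iodosuccinimide, O=C1CCC(=O)N1I
Why: Nickel-catalysed hydroalumination of a terminal alkyl alkyne with this bisphosphine places aluminium on the internal carbon, and iodinolysis gives the 2-iodo-1-alkene. The first hydride equivalent is consumed by the C10 hydroxyl, and the dioxolane and silyl ethers are inert.

Step 20
Reactants: 28 iodoalkene ketal
Product: 29 1-(tert-butyldimethylsilyloxy)-6-[3-(tert-butyldiphenylsilyloxy)propyl]-10-hydroxy-2-(1-iodoethenyl)-10-methylspiro[4.5]decan-7-one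
Conditions: pyridinium p-toluenesulfonate, acetone/H2O (9:1), 55 °C
Reagents that add atoms: water, O
Why: Mild acid-catalysed hydrolysis of the dioxolane; the alkenyl iodide and the two robust silyl ethers tolerate it, and the weak acid keeps enolisation toward C6 slow.

Step 21
Reactants: 29 C7 ketone; 30 isopropenylmagnesium bromide
Product: 31 7-hydroxy-7-(prop-1-en-2-yl) adduct of 29 (C7 epimers)
Conditions: CH2=C(CH3)MgBr, CeCl3, THF, −78 → 0 °C
Reagents that add atoms: none
Why: Organocerium-type addition to a hindered, enolisable ketone proceeds without deprotonating C6 or C8; the new C7 configuration is irrelevant because C7 becomes sp2 in step 22.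

Step 22
Reactants: 31 tertiary allylic alcohol
Product: 32 (2Z)-2-[1-(tert-butyldimethylsilyloxy)-6-[3-(tert-butyldiphenylsilyloxy)propyl]-10-hydroxy-2-(1-iodoethenyl)-10-methylspiro[4.5]decan-7-ylidene]propanal
Conditions: [C5H5NH][CrO3Cl], Celite, CH2Cl2, rt
Reagents that add atoms: none
Why: Babler–Dauben oxidative transposition: the chromate ester of the tertiary allylic alcohol undergoes a [3,3] shift to the primary allylic chromate, which is oxidised to the enal. The methyl group is expected to settle syn to the unsubstituted C8 and the slimmer formyl group syn to the branched C6 (least A(1,3) strain), which is also the geometry of the target.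

Step 23
Reactants: 33 5-bromo-2-methylpent-2-ene; 34 prop-2-yn-1-ol
Product: 37 (2Z)-3-iodo-2-(4-methylpent-3-en-1-yl)prop-2-en-1-ol, via (4-methylpent-3-en-1-yl)magnesium bromide 35 (not isolated), via alkenylmagnesium alkoxide 36 (not isolated)
Conditions: Mg, THF; then 34, CuI (10 mol %), Et2O, 0 °C → rt; then I2, −40 → 0 °C
Reagents that add atoms: iodine, II
Why: Copper-catalysed anti-carbomagnesiation of propargyl alcohol puts the alkyl group on C2 and magnesium on C3 inside a five-membered alkoxide chelate. Iodinolysis with retention gives the iodide cis to the hydroxymethyl group, which is the geometry of the trisubstituted alkene.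

Step 24
Reactants: 37 (2Z)-3-iodo-2-(4-methylpent-3-en-1-yl)prop-2-en-1-ol
Product: 38 tert-butyl{[(2Z)-3-iodo-2-(4-methylpent-3-en-1-yl)prop-2-en-1-yl]oxy}dimethylsilane
Conditions: t-BuMe2SiCl, imidazole, CH2Cl2, rt
Reagents that add atoms: tert-butyl(chloro)dimethylsilane, CC(C)(C)[Si](C)(C)Cl
Why: Standard silylation of a primary allylic alcohol, so that the side-chain hydroxyl shares the final deprotection.

Step 25
Reactants: 38 (Z)-alkenyl iodide; 39 (E)-1,2-bis(tributylstannyl)ethene
Product: 40 tributyl[(1E,3Z)-4-({[tert-butyl(dimethyl)silyl]oxy}methyl)-8-methylnona-1,3,7-trien-1-yl]stannane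
Conditions: 39 (2.5 equiv), Pd2(dba)3 (2.5 mol %), P(2-furyl)3, N-methylpyrrolidone, rt → 40 °C
Reagents that add atoms: none
Why: Stille mono-coupling of an alkenyl iodide with an excess of the bis-stannane retains both alkene geometries and leaves one tin for the union.

Step 26
Reactants: 32 iodoalkene enal; 40 dienylstannane
Product: 41 tris-silyl ether of 42 (C1 and side-chain oxygens as tert-butyldimethylsilyl ethers, C3′ oxygen as tert-butyldiphenylsilyl ether)
Conditions: Pd2(dba)3 (5 mol %), AsPh3, CuI, DMF, rt
Reagents that add atoms: none
Why: Stille coupling of a 2-iodo-1-alkene with an (E)-alkenylstannane at room temperature under neutral conditions; the enal and the free tertiary alcohol are tolerated and all alkene geometries are retained.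

Step 27
Reactants: 41 tris-silyl ether
Product: 42 (2Z)-2-[(1S,2S,5S,6R,10S)-1,10-dihydroxy-2-[(3E,5Z)-6-(hydroxymethyl)-10-methylundeca-1,3,5,9-tetraen-2-yl]-6-(3-hydroxypropyl)-10-methylspiro[4.5]decan-7-ylidene]propanal
Conditions: HF·pyridine, pyridine, THF, 0 °C → rt
Reagents that add atoms: none
Why: Buffered HF removes all three silyl ethers in one operation; basic fluoride is avoided because the enal has γ-hydrogens.

## Compound list

1 | pent-4-enoyl chloride | C=CCCC(=O)Cl | starting material
2 | N-methoxy-N-methylpent-4-enamide | C=CCCC(=O)N(C)OC | intermediate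
3 | 1,2-dibromocyclopent-1-ene | BrC1=C(Br)CCC1 | starting material
4 | (2-bromocyclopent-1-en-1-yl)lithium | [Li]C1=C(Br)CCC1 | intermediate (not isolated)
5 | 1-(2-bromocyclopent-1-en-1-yl)pent-4-en-1-one | C=CCCC(=O)C1=C(Br)CCC1 | intermediate
6 | dimethylzinc | C[Zn]C | starting material
7 | (2S)-2-(2-bromocyclopent-1-en-1-yl)hex-5-en-2-ol | C=CCC[C@](C1=C(Br)CCC1)(C)O | intermediate
8 | (2S)-2-(2-bromocyclopent-1-en-1-yl)hex-5-en-2-yl triethylsilyl ether | C=CCC[C@](C1=C(Br)CCC1)(C)O[Si](CC)(CC)CC | intermediate
9 | (4S)-4-(2-bromocyclopent-1-en-1-yl)-4-(triethylsilyloxy)pentanal | O=CCC[C@](C1=C(Br)CCC1)(C)O[Si](CC)(CC)CC | intermediate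
10 | vinylmagnesium bromide | C=C[Mg]Br | starting material
11 | (6S)-6-(2-bromocyclopent-1-en-1-yl)-6-(triethylsilyloxy)hept-1-en-3-ol (C3 epimers, centre left open) | C=CC(O)CC[C@](C1=C(Br)CCC1)(C)O[Si](CC)(CC)CC | intermediate
12 | tributyl(vinyl)stannane | C=C[Sn](CCCC)(CCCC)CCCC | starting material
13 | (6S)-6-(2-ethenylcyclopent-1-en-1-yl)-6-(triethylsilyloxy)hept-1-en-3-ol (C3 epimers, centre left open) | C=CC(O)CC[C@](C1=C(C=C)CCC1)(C)O[Si](CC)(CC)CC | intermediate
14 | (6S)-6-(2-ethenylcyclopent-1-en-1-yl)-6-(triethylsilyloxy)hept-1-en-3-one | C=CC(=O)CC[C@](C1=C(C=C)CCC1)(C)O[Si](CC)(CC)CC | intermediate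
15 | tricyclic ketone (5S,6S,10S), C1=C3′ alkene, C7 ketone, C10 methyl/triethylsilyloxy | O=C1CC[C@](C)(O[Si](CC)(CC)CC)[C@]23CCCC2=CCC[C@H]13 | intermediate
16 | C7 ethylene ketal of 15 | O1CCOC12CC[C@](C)(O[Si](CC)(CC)CC)[C@]34CCCC3=CCC[C@H]24 | intermediate
17 | 6-(3-oxopropyl)-10-methyl-10-(triethylsilyloxy)spiro[4.5]decane-1,7-dione 7-ethylene ketal | O=C1CCC[C@]12[C@H](CCC=O)C3(OCCO3)CC[C@]2(C)O[Si](CC)(CC)CC | intermediate (not isolated)
18 | 6-(3-hydroxypropyl)-10-methyl-10-(triethylsilyloxy)spiro[4.5]decane-1,7-dione 7-ethylene ketal | O=C1CCC[C@]12[C@H](CCCO)C3(OCCO3)CC[C@]2(C)O[Si](CC)(CC)CC | intermediate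
19 | 6-[3-(tert-butyldiphenylsilyloxy)propyl]-10-methyl-10-(triethylsilyloxy)spiro[4.5]decane-1,7-dione 7-ethylene ketal | O=C1CCC[C@]12[C@H](CCCO[Si](c3ccccc3)(c3ccccc3)C(C)(C)C)C3(OCCO3)CC[C@]2(C)O[Si](CC)(CC)CC | intermediate
20 | C1 enol triflate of 19 | FC(F)(F)S(=O)(=O)OC1=CCC[C@]12[C@H](CCCO[Si](c3ccccc3)(c3ccccc3)C(C)(C)C)C3(OCCO3)CC[C@]2(C)O[Si](CC)(CC)CC | intermediate
21 | 6-[3-(tert-butyldiphenylsilyloxy)propyl]-10-methyl-10-(triethylsilyloxy)spiro[4.5]dec-1-en-7-one ethylene ketal | C1=CCC[C@]12[C@H](CCCO[Si](c3ccccc3)(c3ccccc3)C(C)(C)C)C3(OCCO3)CC[C@]2(C)O[Si](CC)(CC)CC | intermediate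
22 | 6-[3-(tert-butyldiphenylsilyloxy)propyl]-10-hydroxy-10-methylspiro[4.5]dec-1-en-7-one ethylene ketal | C1=CCC[C@]12[C@H](CCCO[Si](c3ccccc3)(c3ccccc3)C(C)(C)C)C3(OCCO3)CC[C@]2(C)O | intermediate
23 | 1,2-epoxide of 22, oxirane oxygen syn to C10 | O1[C@H]2CC[C@]3([C@H](CCCO[Si](c4ccccc4)(c4ccccc4)C(C)(C)C)C4(OCCO4)CC[C@]3(C)O)[C@@H]12 | intermediate
24 | ethynyltrimethylsilane | C#C[Si](C)(C)C | starting material
25 | 2-[(trimethylsilyl)ethynyl] analogue of 26 | C[Si](C)(C)C#C[C@@H]1CC[C@]2([C@H](CCCO[Si](c3ccccc3)(c3ccccc3)C(C)(C)C)C3(OCCO3)CC[C@]2(C)O)[C@H]1O | intermediate (not isolated)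
26 | 2-ethynyl-6-[3-(tert-butyldiphenylsilyloxy)propyl]-1,10-dihydroxy-10-methylspiro[4.5]decan-7-one ethylene ketal | C#C[C@@H]1CC[C@]2([C@H](CCCO[Si](c3ccccc3)(c3ccccc3)C(C)(C)C)C3(OCCO3)CC[C@]2(C)O)[C@H]1O | intermediate
27 | C1 tert-butyldimethylsilyl ether of 26 | C#C[C@@H]1CC[C@]2([C@H](CCCO[Si](c3ccccc3)(c3ccccc3)C(C)(C)C)C3(OCCO3)CC[C@]2(C)O)[C@H]1O[Si](C)(C)C(C)(C)C | intermediate
28 | 2-(1-iodoethenyl) analogue of 27 | C=C(I)[C@@H]1CC[C@]2([C@H](CCCO[Si](c3ccccc3)(c3ccccc3)C(C)(C)C)C3(OCCO3)CC[C@]2(C)O)[C@H]1O[Si](C)(C)C(C)(C)C | intermediate
29 | 1-(tert-butyldimethylsilyloxy)-6-[3-(tert-butyldiphenylsilyloxy)propyl]-10-hydroxy-2-(1-iodoethenyl)-10-methylspiro[4.5]decan-7-one | C=C(I)[C@@H]1CC[C@]2([C@H](CCCO[Si](c3ccccc3)(c3ccccc3)C(C)(C)C)C(=O)CC[C@]2(C)O)[C@H]1O[Si](C)(C)C(C)(C)C | intermediate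
30 | isopropenylmagnesium bromide | CC(=C)[Mg]Br | starting material
31 | 7-hydroxy-7-(prop-1-en-2-yl) adduct of 29 (C7 epimers, centre left open) | C=C(I)[C@@H]1CC[C@]2([C@H](CCCO[Si](c3ccccc3)(c3ccccc3)C(C)(C)C)C(O)(C(C)=C)CC[C@]2(C)O)[C@H]1O[Si](C)(C)C(C)(C)C | intermediate
32 | (2Z)-2-[1-(tert-butyldimethylsilyloxy)-6-[3-(tert-butyldiphenylsilyloxy)propyl]-10-hydroxy-2-(1-iodoethenyl)-10-methylspiro[4.5]decan-7-ylidene]propanal | C=C(I)[C@@H]1CC[C@]2([C@H](CCCO[Si](c3ccccc3)(c3ccccc3)C(C)(C)C)/C(=C(/C)C=O)CC[C@]2(C)O)[C@H]1O[Si](C)(C)C(C)(C)C | intermediate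
33 | 5-bromo-2-methylpent-2-ene | CC(C)=CCCBr | starting material
34 | prop-2-yn-1-ol | C#CCO | starting material
35 | (4-methylpent-3-en-1-yl)magnesium bromide | CC(C)=CCC[Mg]Br | intermediate (not isolated)
36 | 4-(4-methylpent-3-en-1-yl)-2,5-dihydro-1,2-oxamagnesole (alkenylmagnesium alkoxide) | CC(C)=CCCC1=C[Mg]OC1 | intermediate (not isolated)
37 | (2Z)-3-iodo-2-(4-methylpent-3-en-1-yl)prop-2-en-1-ol | I/C=C(\CO)CCC=C(C)C | intermediate
38 | tert-butyl{[(2Z)-3-iodo-2-(4-methylpent-3-en-1-yl)prop-2-en-1-yl]oxy}dimethylsilane | I/C=C(\CO[Si](C)(C)C(C)(C)C)CCC=C(C)C | intermediate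
39 | (E)-1,2-bis(tributylstannyl)ethene | CCCC[Sn](CCCC)(CCCC)/C=C/[Sn](CCCC)(CCCC)CCCC | starting material
40 | tributyl[(1E,3Z)-4-({[tert-butyl(dimethyl)silyl]oxy}methyl)-8-methylnona-1,3,7-trien-1-yl]stannane | CCCC[Sn](CCCC)(CCCC)/C=C/C=C(\CO[Si](C)(C)C(C)(C)C)CCC=C(C)C | intermediate
41 | tris-silyl ether of 42 | C=C(/C=C/C=C(\CO[Si](C)(C)C(C)(C)C)CCC=C(C)C)[C@@H]1CC[C@]2([C@H](CCCO[Si](c3ccccc3)(c3ccccc3)C(C)(C)C)/C(=C(/C)C=O)CC[C@]2(C)O)[C@H]1O[Si](C)(C)C(C)(C)C | intermediate
42 | (2Z)-2-[(1S,2S,5S,6R,10S)-1,10-dihydroxy-2-[(3E,5Z)-6-(hydroxymethyl)-10-methylundeca-1,3,5,9-tetraen-2-yl]-6-(3-hydroxypropyl)-10-methylspiro[4.5]decan-7-ylidene]propanal | C=C(/C=C/C=C(\CO)CCC=C(C)C)[C@@H]1CC[C@]2([C@H](CCCO)/C(=C(/C)C=O)CC[C@]2(C)O)[C@H]1O | target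

## Step count and least certain steps

Total: 27 steps. Longest linear sequence: 24 steps (steps 1–22, 26 and 27); the side-chain branch is steps 23–25.

**Step 9 (key step).** The most likely failure is poor discrimination between the two cis-fused transition states, because the oxygen and the methyl group of C10 differ only moderately in their demand for the inside position; this would give the C5,C6-bis-epimer alongside 15. Polymerisation of the vinyl ketone before the hindered diene terminus reacts is a second risk. The fallback changes the controlling group, not just the conditions. It sets out from 13: fluoride removes the silyl group to give (6S)-6-(2-ethenylcyclopent-1-en-1-yl)hept-1-ene-3,6-diol F1. MnO2 oxidises only the allylic alcohol to (6S)-6-(2-ethenylcyclopent-1-en-1-yl)-6-hydroxyhept-1-en-3-one F2, in which the bare hydroxyl is the smallest possible oxygen substituent for the inside position. Cycloaddition then gives the hydroxy tricycle F3, and silylation with Et3SiOTf returns to the route at 15.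

**Step 3.** Methyl transfer to a ketone whose second flank is a chain and not a methyl group may be slow and less selective, and conjugate displacement of the vinylic bromide can compete. The fallback forms the other C–C bond of the carbinol asymmetrically. It sets out from 3: the lithium reagent 4 is acylated with N-methoxy-N-methylacetamide to give 1-(2-bromocyclopent-1-en-1-yl)ethan-1-one F4, a methyl ketone of the class this catalyst handles best. Salt-free di(but-3-en-1-yl)zinc F5, prepared from but-3-enylmagnesium bromide and ZnCl2, is then added under the same titanium catalyst with the appropriate ligand antipode. The sequence comes back at 7.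

**Step 16.** Vanadium delivery from a hindered tertiary homoallylic hydroxyl may be sluggish, which would let undirected epoxidation from the C6 face intrude. The fallback builds the same epoxide indirectly and sets out from 21. N-bromosuccinimide in aqueous dimethoxyethane should form the bromonium ion on the face away from the C10 silyl ether; water opens it at C2 to give the trans bromohydrin (1-bromo-2-hydroxy) F6. K2CO3 in methanol closes it to the silyl-protected epoxide F7 with the oxygen syn to C10, and HF·pyridine then rejoins the route at 23.

**Step 19.** Internal selectivity of the hydroalumination may erode next to a branched carbon flanked by a silyloxy group, and the aluminium hydride may attack the ketal. The fallback uses a different hydrometalation and sets out from 27: Mo(CO)3(CNt-Bu)3-catalysed hydrostannation with Bu3SnH gives the internal alkenylstannane, the 2-[1-(tributylstannyl)ethenyl] analogue of 27 F8, and iodine converts it into 28.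

**Step 22.** The tertiary allylic alcohol may dehydrate on the acidic chromium reagent, or the enal may form as a mixture of geometries if the preference for formyl syn to C6 is small. The fallback replaces addition/transposition by olefination and sets out from 29. A Horner–Wadsworth–Emmons reaction with the sodium salt of diethyl (1-cyanoethyl)phosphonate gives the tetrasubstituted nitrile, the (2Z)-2-(spirodecan-7-ylidene)propanenitrile analogue of 32 F9, whose small linear cyano group should sit syn to the branched C6 more decisively. Reduction with i-Bu2AlH at −78 °C and mild acidic hydrolysis of the imine returns to the route at 32.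

## Further compounds

F1 | step 9 | (6S)-6-(2-ethenylcyclopent-1-en-1-yl)hept-1-ene-3,6-diol (C3 epimers) | C=CC(O)CC[C@](C1=C(C=C)CCC1)(C)O
F2 | step 9 | (6S)-6-(2-ethenylcyclopent-1-en-1-yl)-6-hydroxyhept-1-en-3-one | C=CC(=O)CC[C@](C1=C(C=C)CCC1)(C)O
F3 | step 9 | C10 hydroxy analogue of tricyclic ketone 15 | O=C1CC[C@](C)(O)[C@]23CCCC2=CCC[C@H]13
F4 | step 3 | 1-(2-bromocyclopent-1-en-1-yl)ethan-1-one | CC(=O)C1=C(Br)CCC1
F5 | step 3 | di(but-3-en-1-yl)zinc | C=CCC[Zn]CCC=C
F6 | step 16 | trans bromohydrin of 21 (C1 bromide on the C6 face, C2 hydroxyl on the C10 face) | O[C@H]1CC[C@]2([C@H](CCCO[Si](c3ccccc3)(c3ccccc3)C(C)(C)C)C3(OCCO3)CC[C@]2(C)O[Si](CC)(CC)CC)[C@@H]1Br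
F7 | step 16 | C10 triethylsilyl ether of epoxide 23 | O1[C@H]2CC[C@]3([C@H](CCCO[Si](c4ccccc4)(c4ccccc4)C(C)(C)C)C4(OCCO4)CC[C@]3(C)O[Si](CC)(CC)CC)[C@@H]12
F8 | step 19 | 2-[1-(tributylstannyl)ethenyl] analogue of 27 | C=C([Sn](CCCC)(CCCC)CCCC)[C@@H]1CC[C@]2([C@H](CCCO[Si](c3ccccc3)(c3ccccc3)C(C)(C)C)C3(OCCO3)CC[C@]2(C)O)[C@H]1O[Si](C)(C)C(C)(C)C
F9 | step 22 | (2Z)-2-(spirodecan-7-ylidene)propanenitrile analogue of 32 | C=C(I)[C@@H]1CC[C@]2([C@H](CCCO[Si](c3ccccc3)(c3ccccc3)C(C)(C)C)/C(=C(/C)C#N)CC[C@]2(C)O)[C@H]1O[Si](C)(C)C(C)(C)C
A1 | alternative 1 | open-chain iodo keto diester (C9 iodide, C10 acetyl, C1 methyl ester, tert-butyl ester arm) | CC(C)(C)OC(=O)CCC[C@](C(C)=O)([C@H](CCCO[Si](C)(C)C(C)(C)C)[C@@H](O[Si](C)(C)C(C)(C)C)CCI)C(=O)OC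
A2 | alternative 1 | ring B hydroxy ester with the C5, C6 and C10 stereotriad | CC(C)(C)OC(=O)CCC[C@]1([C@H](CCCO[Si](C)(C)C(C)(C)C)[C@@H](O[Si](C)(C)C(C)(C)C)CC[C@]1(C)O)C(=O)OC
A3 | alternative 2 | 1-alkenylcyclobutanol aldehyde (C7 aldehyde, C5=C6 alkene of open geometry, C10 silyl ether) | O=CCC[C@](C)(O[Si](CC)(CC)CC)C(=CCCCO[Si](C)(C)C(C)(C)C)C1(O)CCC1
A4 | alternative 2 | spiro[4.5]decan-1-one with C7 hydroxyl, C6 arm and C10 silyl ether | O=C1CCC[C@]12[C@H](CCCO[Si](C)(C)C(C)(C)C)[C@@H](O)CC[C@]2(C)O[Si](CC)(CC)CC
A5 | alternative 3 | methyl 3-(tert-butyldimethylsilyloxy)-6-oxocyclohex-1-ene-1-carboxylate | COC(=O)C1=C[C@@H](O[Si](C)(C)C(C)(C)C)CCC1=O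
A6 | alternative 3 | [3-(tert-butyldimethylsilyloxy)propyl]magnesium bromide | Br[Mg]CCCO[Si](C)(C)C(C)(C)C
A7 | alternative 3 | methyl (E)-4-bromobut-2-enoate | COC(=O)/C=C/CBr
A8 | alternative 3 | ring B keto diester with quaternary C5 and the C6 arm | COC(=O)/C=C/C[C@]1([C@H](CCCO[Si](C)(C)C(C)(C)C)[C@@H](O[Si](C)(C)C(C)(C)C)CCC1=O)C(=O)OC
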